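At 1.5 h the maple flask has to be judged from readings that stop at 50.0 min; the oak run, 6.00 K hotter, stands beside it.

| flask | J | G | Q | temperature | remark | time |
|---|---|---|---|---|---|---|
| maple | 0.80 M | 1.44 M | 19 mM | 90 °C | the very flask that is asked about, followed so far |  |
| oak | 0.80 M | 1.44 M | 19 mM | 96 °C | run made earlier |  |
| flask | 0.80 M | 1.44 M | 19 mM | 90 °C |  | 1.5 h |

| run | time / min | Z / % |
|---|---|---|
| maple | 4.00 | 7.0 |
| maple | 10.0 | 15.6 |
| maple | 20.0 | 23.2 |
| maple | 30.0 | 26.6 |
| maple | 40.0 | 28.7 |
| maple | 50.0 | 28.9 |
| oak | 4.00 | 9.7 |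
| oak | 10.0 | 19.2 |
| oak | 20.0 | 25.6 |
| oak | 30.0 | 28.1 |
| oak | 40.0 | 29.1 |
| oak | 50.0 | 29.9 |

(readings scatter by 0.5 percentage points)

- Z, in percent of the J first charged, at 1.5 h
- what to do for the largest gain in Z; "none" if nothing gains more than 2 percentage points (grey / violet / blue / ochre / none)
- Z present, in percent of the J first charged, after violet
- Z present, in percent of the J first charged, after blue

- grey: at 1.5 h add Q, 100 % of the amount charged, then wait 3.0 h
- violet: at 1.5 h raise the temperature by 10 K, then wait 3.0 h
- blue: at 1.5 h take out 90 % of the L then present, then wait 3.0 h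
- ochre: change nothing and wait 3.0 h more

- additions leave the volume as it is

Two extreme versions of the flask can be solved in the head. With no way back, Z would keep its first pace, 7.0 % in 4.00 min, until J, the limiting reagent ( 1.80 equivalents of G), reached 100 %. With balance reached at once, Z would stand from the start at the plateau, 28.9 % at the last maple reading. The real flask can be expected to keep close to the first version well before the crossing time, 16.5 min, where that first pace meets the plateau, and close to the second well beyond it. The reading time lies 5.45 crossing times out, so the maple flask is then under thermodynamic control, with Z near 28.9 %.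

Oak starts 1.39 times faster, yet its last reading stands 1 percentage point higher, against a scatter of 0.5 points on each reading, so the readings show a balance and give violet no measured lever. Taking J + G ⇌ Z + L one for one, that balance is carried by the plateau quotient cZ·cL/(cJ·cG) at standstill, 0.0777, with cZ at plateau 0.231 M. Grey and ochre leave this quotient where it stands, whereas blue cuts cL to a tenth of its value, and solving the quotient again puts Z at 41.3 %.

The forecast reads the plateaus alike (“a true equilibrium”) and gives 29.4 % now, blue as the choice, 30.8 % after violet and 42 % after blue, which stands 0.70 points above this reckoning.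

The flask gives 30.5 % at 1.5 h and blue as the choice: blue reaches 43.5 %, a gain of 13 points, while violet ends lower at 28.5 %. Its scheme is:

    D ⇌ L + X (K = 1.13 M, k = 5.79 /min, Ea = 97.0 kJ/mol, ΔH = 30.0 kJ/mol)
    X ⇌ Q + Z (K = 0.180 M, k = 69.4 /min, Ea = 89.0 kJ/mol, ΔH = −20.0 kJ/mol)
    J + Q ⇌ E (K = 1.80 /M, k = 9.13 /M/min, Ea = 44.0 kJ/mol, ΔH = −27.0 kJ/mol)
    G + E ⇌ D (K = 0.262 /M, k = 157 /M/min, Ea = 69.0 kJ/mol, ΔH = −3.00 kJ/mol)
    (constants at 90 °C)

Blue ends 2.2 points above the quotient's figure. A neighbouring flask has the same recipe with 0.20 M of J, so 7.20 equiv of G; the same quotient, 0.0777, puts its Z at 50.7 %, and that flask stands at 51.5 % at 1.5 h.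

The numbers in the tables were computed for substances that don't exist, and the scatter is random.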